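The route rests on reading the 2,2-dimethyl-2H-pyran fused to ring B (oxygen on C4', carbon on C5') as the closed valence tautomer of an ortho-quinone methide. Pyran C4 is then a former salicylaldehyde carbon. Starting from 5-bromo-2,4-dihydroxybenzaldehyde and 2-methylprop-1-enylboronic acid, one operation combines an amine-catalysed Petasis reaction, amine expulsion and oxa-6π electrocyclization. This forges the C3–C4 bond and then closes the pyran at its O–CMe2 bond, and the aldehyde position dictates the linear fusion. The surviving bromine becomes a boronic acid. A rhodium-catalysed asymmetric 1,4-addition joins it to an 8-alkylated, protected 5,7-dihydroxychromone and sets C2 as S. Acetal removal completes the synthesis.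

Key step: step 1

Assumption: the (S)-configured biaryl bisphosphine is taken to deliver the aryl group to the chromone face that gives (2S), by analogy with the established facial model for 2-cyclohexenone; if the sense is opposite, the (R)-ligand is used and nothing else changes.
Assumption: 5-bromo-2,4-dihydroxybenzaldehyde, (2-methylprop-1-en-1-yl)boronic acid, 5,7-dihydroxychromone and 2-methylbut-3-en-2-ol are taken as catalogue chemicals.

Step 1
Reactants: 1 5-bromo-2,4-dihydroxybenzaldehyde; 2 (2-methylprop-1-en-1-yl)boronic acid
Product: 5 6-bromo-2,2-dimethyl-2H-chromen-7-ol, via Petasis aminophenol 3 (not isolated), via ortho-quinone methide 4 (not isolated)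
Conditions: Bn2NH (20 mol %), 1,4-dioxane, 90 °C, N2
Reagents that add atoms: none
Why: Dibenzylamine condenses with the aldehyde of 1 to an iminium ion while the ortho phenol (the later pyran oxygen) binds boronic acid 2 as a tetracoordinate boronate, which delivers the 2-methylpropenyl group intramolecularly to the iminium carbon (Petasis borono-Mannich reaction) to give 3; at 90 °C the protonated amine is expelled with the push of both ring oxygens, which returns the catalyst and dearomatizes ring B to the 1-oxatriene 4. The closest known reaction type is the amine-catalysed Petasis synthesis of 2H-chromenes from salicylaldehydes and alkenylboronic acids. The single ring closes by a thermal disrotatory oxa-6π electrocyclization of the (Z)-quinone methide, in which the carbonyl oxygen bonds to the dimethyl-substituted diene terminus and ring B regains aromaticity, so the hindered tertiary C–O bond forms without ionic substitution at a tertiary centre. No stereocenter is created. The step needs regioselectivity (linear, not angular, fusion) and chemoselectivity between the two phenols: the aldehyde carbon already sits at the future C5' position, only the hydroxyl ortho to it can direct the boronate transfer and belong to the six-atom array, the para hydroxyl can only give a para-quinone methide tautomer that cannot cyclize and returns by proton transfer, and E/Z equilibration of 4 occurs by reversible amine addition. The aryl bromide is inert under these metal-free conditions and is kept as the handle for fragment union.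

Step 2
Reactants: 5 6-bromo-2,2-dimethyl-2H-chromen-7-ol
Product: 6 6-bromo-7-(methoxymethoxy)-2,2-dimethyl-2H-chromene
Conditions: NaH, MOMCl, DMF, 0 °C to rt
Reagents that add atoms: chloromethyl methyl ether (MOMCl), COCCl
Why: Williamson-type O-alkylation of the sodium phenoxide masks the acidic proton before lithiation, and the acetal later leaves under the same conditions as the ring A acetals.

Step 3
Reactants: 6 6-bromo-7-(methoxymethoxy)-2,2-dimethyl-2H-chromene
Product: 9 [7-(methoxymethoxy)-2,2-dimethyl-2H-chromen-6-yl]boronic acid, via aryllithium 7 (not isolated), via lithium aryltriisopropoxyborate 8 (not isolated)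
Conditions: n-BuLi, THF, −78 °C; B(OiPr)3, −78 °C to rt; 1 M HCl to pH 5, 0 °C
Reagents that add atoms: triisopropyl borate, CC(C)OB(OC(C)C)OC(C)C; water, O
Why: In this lithiation–borylation, bromine–lithium exchange at −78 °C (assisted by the ortho acetal oxygen) is faster than any attack on the pyran alkene, the borate ester traps the aryllithium as ate complex 8, and brief mild hydrolysis frees the boronic acid without touching the MOM ether.

Step 4
Reactants: 10 5,7-dihydroxy-4H-chromen-4-one
Product: 11 5,7-bis(methoxymethoxy)-4H-chromen-4-one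
Conditions: NaH (2.5 equiv), MOMCl (2.5 equiv), DMF, 0 °C to rt
Reagents that add atoms: chloromethyl methyl ether (MOMCl), COCCl
Why: NaH deprotonates both phenols, including the hydrogen-bonded 5-OH, so double Williamson-type O-alkylation should give the bis-acetal and make both ring A oxygens equal donors for the next step.

Step 5
Reactants: 11 5,7-bis(methoxymethoxy)-4H-chromen-4-one
Product: 12 8-iodo-5,7-bis(methoxymethoxy)-4H-chromen-4-one
Conditions: NIS (1.05 equiv), DMF, rt to 40 °C, dark
Reagents that add atoms: N-iodosuccinimide, O=C1CCC(=O)N1I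
Why: In this electrophilic aromatic iodination, C8 (ortho to the 7-oxygen and to O1, para to the 5-oxygen) is the more accessible of the two activated ring A positions because C6 lies between two MOM ethers, in line with the known C8 preference of fully O-alkylated 5,7-dioxygenated chromones and flavones.

Step 6
Reactants: 12 8-iodo-5,7-bis(methoxymethoxy)-4H-chromen-4-one; 13 2-methylbut-3-en-2-ol
Product: 15 8-(3-hydroxy-3-methylbutyl)-5,7-bis(methoxymethoxy)-4H-chromen-4-one, via B-alkyl-9-BBN borane 14 (not isolated)
Conditions: 13, 9-BBN-H, THF, 0 °C to rt; then 12, Pd(dppf)Cl2 (5 mol %), aq K3PO4, DMF, 50 °C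
Reagents that add atoms: none
Why: Anti-Markovnikov hydroboration of the monosubstituted alkene gives primary borane 14, which after activation by aqueous base undergoes B-alkyl Suzuki–Miyaura coupling with the aryl iodide (dppf suppresses β-hydride elimination), so the saturated side chain arrives with its tertiary alcohol in place and no hydrogenation is needed near the C2=C3 bond.

Step 7
Reactants: 15 8-(3-hydroxy-3-methylbutyl)-5,7-bis(methoxymethoxy)-4H-chromen-4-one; 9 [7-(methoxymethoxy)-2,2-dimethyl-2H-chromen-6-yl]boronic acid
Product: 16 (2S)-8-(3-hydroxy-3-methylbutyl)-5,7-bis(methoxymethoxy)-2-[7-(methoxymethoxy)-2,2-dimethyl-2H-chromen-6-yl]-2,3-dihydro-4H-chromen-4-one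
Conditions: 9 (2 equiv), [Rh(OH)(cod)]2 (2.5 mol %), (S)-MeO-F12-BIPHEP [(S)-6,6'-dimethoxybiphenyl-2,2'-diylbis(bis(3,4,5-trifluorophenyl)phosphine), 5.5 mol %], toluene/H2O 10:1, 40 °C
Reagents that add atoms: none
Why: In this Hayashi–Miyaura-type asymmetric 1,4-addition of an arylboronic acid to a chromone, transmetalation gives an aryl-rhodium species that carbometalates C2=C3 on the enantioface left open by the C2-symmetric electron-poor bisphosphine, water protonates the oxa-π-allyl rhodium to release the (2S)-flavanone, and the near-neutral medium avoids retro-oxa-Michael ring opening.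

Step 8
Reactants: 16 (2S)-8-(3-hydroxy-3-methylbutyl)-5,7-bis(methoxymethoxy)-2-[7-(methoxymethoxy)-2,2-dimethyl-2H-chromen-6-yl]-2,3-dihydro-4H-chromen-4-one
Product: 17 (2S)-5,7-dihydroxy-8-(3-hydroxy-3-methylbutyl)-2-(7-hydroxy-2,2-dimethyl-2H-chromen-6-yl)-2,3-dihydro-4H-chromen-4-one
Conditions: HCl (cat., about 0.3 M), MeOH, 35 °C; NaHCO3 quench to pH 6
Reagents that add atoms: none
Why: Acid-catalysed acetal exchange with methanol cleaves the three phenolic MOM ethers under conditions mild enough to spare the tertiary alcohol and the pyran alkene, and the absence of base keeps C2 away from the retro-oxa-Michael pathway that would scramble it.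

Compound list
1 | 5-bromo-2,4-dihydroxybenzaldehyde | O=Cc1cc(Br)c(O)cc1O | starting material
2 | (2-methylprop-1-en-1-yl)boronic acid | CC(C)=CB(O)O | starting material
3 | 4-bromo-6-[1-(dibenzylamino)-3-methylbut-2-en-1-yl]benzene-1,3-diol (racemic) | CC(C)=CC(N(Cc1ccccc1)Cc1ccccc1)c1cc(Br)c(O)cc1O | intermediate
4 | (6Z)-4-bromo-3-hydroxy-6-(3-methylbut-2-en-1-ylidene)cyclohexa-2,4-dien-1-one | O=C1C=C(O)C(Br)=C/C1=C/C=C(C)C | intermediate
5 | 6-bromo-2,2-dimethyl-2H-chromen-7-ol | CC1(C)C=Cc2cc(Br)c(O)cc2O1 | intermediate
6 | 6-bromo-7-(methoxymethoxy)-2,2-dimethyl-2H-chromene | COCOc1cc2c(cc1Br)C=CC(C)(C)O2 | intermediate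
7 | [7-(methoxymethoxy)-2,2-dimethyl-2H-chromen-6-yl]lithium | [Li]c1cc2c(cc1OCOC)C=CC(C)(C)O2 | intermediate
8 | lithium [7-(methoxymethoxy)-2,2-dimethyl-2H-chromen-6-yl]triisopropoxyborate | [Li+].CC(C)O[B-](OC(C)C)(OC(C)C)c1cc2c(cc1OCOC)C=CC(C)(C)O2 | intermediate
9 | [7-(methoxymethoxy)-2,2-dimethyl-2H-chromen-6-yl]boronic acid | COCOc1cc2c(cc1B(O)O)C=CC(C)(C)O2 | intermediate
10 | 5,7-dihydroxy-4H-chromen-4-one | O=c1ccoc2cc(O)cc(O)c12 | starting material
11 | 5,7-bis(methoxymethoxy)-4H-chromen-4-one | COCOc1cc(OCOC)c2c(=O)ccoc2c1 | intermediate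
12 | 8-iodo-5,7-bis(methoxymethoxy)-4H-chromen-4-one | COCOc1cc(OCOC)c2c(=O)ccoc2c1I | intermediate
13 | 2-methylbut-3-en-2-ol | C=CC(C)(C)O | starting material
14 | 4-(9-borabicyclo[3.3.1]nonan-9-yl)-2-methylbutan-2-ol | CC(C)(O)CCB1C2CCCC1CCC2 | intermediate
15 | 8-(3-hydroxy-3-methylbutyl)-5,7-bis(methoxymethoxy)-4H-chromen-4-one | COCOc1cc(OCOC)c2c(=O)ccoc2c1CCC(C)(C)O | intermediate
16 | (2S)-8-(3-hydroxy-3-methylbutyl)-5,7-bis(methoxymethoxy)-2-[7-(methoxymethoxy)-2,2-dimethyl-2H-chromen-6-yl]-2,3-dihydro-4H-chromen-4-one | CC(C)(O)CCc1c(OCOC)cc(OCOC)c2c1O[C@H](c1cc3c(cc1OCOC)OC(C)(C)C=C3)CC2=O | intermediate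
17 | (2S)-5,7-dihydroxy-8-(3-hydroxy-3-methylbutyl)-2-(7-hydroxy-2,2-dimethyl-2H-chromen-6-yl)-2,3-dihydro-4H-chromen-4-one | CC(C)(O)CCc1c(O)cc(O)c2c1O[C@H](c1cc3c(cc1O)OC(C)(C)C=C3)CC2=O | target

Total step count: 8. Longest linear sequence: 5 steps (steps 1, 2, 3, 7, 8, or equally steps 4, 5, 6, 7, 8).

Steps most likely to fail

1. Step 7.
- **Risk:** Protodeboronation of the ortho- and para-oxygenated boronic acid may outrun carbometalation of the electron-rich, hindered chromone. Slow turnover may also allow partial ring opening and loss of enantiopurity.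
- **Fallback:** This forms the C2–O1 bond instead of the C2–C1' bond. It sets out from 15 and 6 and comes back at 16.
- Chromone 15 is opened and deformylated with aqueous NaOH in EtOH to give 1-[2-hydroxy-3-(3-hydroxy-3-methylbutyl)-4,6-bis(methoxymethoxy)phenyl]ethanone F1. Its only free phenol lies next to the side chain, so the 8-substitution pattern is kept.
- Aryllithium 7, generated from 6 as before, is quenched with DMF to give 7-(methoxymethoxy)-2,2-dimethyl-2H-chromene-6-carbaldehyde F2.
- Claisen–Schmidt condensation of the two (KOH, EtOH, rt) should give (E)-1-[2-hydroxy-3-(3-hydroxy-3-methylbutyl)-4,6-bis(methoxymethoxy)phenyl]-3-[7-(methoxymethoxy)-2,2-dimethyl-2H-chromen-6-yl]prop-2-en-1-one F3.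
- F3 is closed to 16 by an enantioselective intramolecular oxa-Michael addition under a cinchona-derived bifunctional thiourea, with the pseudo-enantiomer chosen for the 2S sense. Enrichment by crystallization or chromatography on a chiral phase follows if needed.

2. Step 8.
- **Risk:** Under protic acid, the tertiary alcohol may ionize and be captured by the freed 7-OH (chroman closure). Ionization of the doubly donor-stabilized benzylic C2–O1 bond (racemization) may also compete with acetal cleavage.
- **Fallback:** This replaces solvolysis by non-protic silyl transfer. It sets out from 16 and comes back at 17.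
- Treatment with TMSOTf and 2,2'-bipyridyl in MeCN at 0 °C should exchange each aryl MOM ether for a silyl ether and cap the tertiary alcohol. The product is (2S)-2-[2,2-dimethyl-7-(trimethylsilyloxy)-2H-chromen-6-yl]-8-[3-methyl-3-(trimethylsilyloxy)butyl]-5,7-bis(trimethylsilyloxy)-2,3-dihydro-4H-chromen-4-one F4.
- F4 is desilylated with Et3N·3HF in THF at 0 °C, a buffered and essentially neutral medium, to give 17.

3. Step 1.
- **Risk:** Iminium formation from the strongly donor-substituted aldehyde may be sluggish. The quinone methide may also be consumed by conjugate addition of the product phenol (oligomerization) before it can electrocyclize.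
- **Fallback:** This makes the C3–C4 bond by carbonyl addition of an organomagnesium reagent instead of a borono-Mannich transfer. It sets out from 1 and comes back at 5.
- Excess 2-methylprop-1-enylmagnesium bromide (3.3 equiv, THF, 0 °C to rt) adds to the bis-phenoxide of 1 to give 4-bromo-6-(1-hydroxy-3-methylbut-2-en-1-yl)benzene-1,3-diol F5.
- Warming F5 in dilute toluene with PPTS removes water to give the same quinone methide 4, which closes to 5.

Further compounds
F1 | step 7 | 1-[2-hydroxy-3-(3-hydroxy-3-methylbutyl)-4,6-bis(methoxymethoxy)phenyl]ethanone | CC(=O)c1c(O)c(CCC(C)(C)O)c(OCOC)cc1OCOC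
F2 | step 7 | 7-(methoxymethoxy)-2,2-dimethyl-2H-chromene-6-carbaldehyde | COCOc1cc2c(cc1C=O)C=CC(C)(C)O2
F3 | step 7 | (E)-1-[2-hydroxy-3-(3-hydroxy-3-methylbutyl)-4,6-bis(methoxymethoxy)phenyl]-3-[7-(methoxymethoxy)-2,2-dimethyl-2H-chromen-6-yl]prop-2-en-1-one | CC(C)(O)CCc1c(O)c(C(=O)/C=C/c2cc3c(cc2OCOC)OC(C)(C)C=C3)c(OCOC)cc1OCOC
F4 | step 8 | (2S)-2-[2,2-dimethyl-7-(trimethylsilyloxy)-2H-chromen-6-yl]-8-[3-methyl-3-(trimethylsilyloxy)butyl]-5,7-bis(trimethylsilyloxy)-2,3-dihydro-4H-chromen-4-one | CC(C)(O[Si](C)(C)C)CCc1c(O[Si](C)(C)C)cc(O[Si](C)(C)C)c2c1O[C@H](c1cc3c(cc1O[Si](C)(C)C)OC(C)(C)C=C3)CC2=O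
F5 | step 1 | 4-bromo-6-(1-hydroxy-3-methylbut-2-en-1-yl)benzene-1,3-diol (racemic) | CC(C)=CC(O)c1cc(Br)c(O)cc1O
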